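The benzene ring carries the C1 hydroxyl para to the C4 methoxy group, which is the 4-methoxyphenol pattern of a carbene benzannulation. The retrosynthesis therefore cuts C4–C5, C6–C1 and C1–C2 together.
Three pieces result. C2–C3–C4 with both methoxy groups is a (2-methoxyvinyl)(methoxy)carbene chromium complex, C5–C6 with the C21 chain is tricos-1-yne, and C1 is a carbonyl ligand of chromium.
The alkyne comes from 1-docosanol by oxidation and one-carbon homologation. The carbene comes from methyl (E)-3-methoxyacrylate through its sodium salt and acid chloride, acylation of Na2Cr(CO)5 and O-methylation.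
The only ring arises in the last step, with the chain already attached to the alkyne, and work-up in air frees the phenol.
The target has no stereocentre. The one stereo-element on the way, the E enol ether of the carbene, comes from the commercial acrylate and is erased on aromatisation.

Key step: step 6

Remark: ring atoms are numbered C1 (OH), C2 (OMe), C3 (H), C4 (OMe), C5 (H), C6 (C21 chain). In SMILES the carbonyl ligands are drawn as Cr=C=O and the η6 arene–chromium bond as a dot.

Step 1
Reactants: 1 1-docosanol
Product: 2 docosanal
Conditions: IBX, EtOAc, 80 °C; filter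
Reagents that add atoms: none
Why: IBX oxidation of a primary alcohol stops at the aldehyde, and hot ethyl acetate dissolves the waxy C22 alcohol while the reagent and its reduced form stay insoluble and are filtered off.

Step 2
Reactants: 2 docosanal
Product: 3 tricos-1-yne
Conditions: dimethyl (1-diazo-2-oxopropyl)phosphonate, K2CO3, THF–MeOH, rt
Reagents that add atoms: dimethyl (1-diazo-2-oxopropyl)phosphonate, CC(=O)C(=[N+]=[N-])P(=O)(OC)OC
Why: In the Ohira–Bestmann variant of the Seyferth–Gilbert homologation, methanolysis of the reagent gives the diazomethylphosphonate anion, which olefinates the aldehyde, and loss of N2 with a 1,2-hydrogen shift should turn the C22 aldehyde into the C23 terminal alkyne under base mild enough for an enolisable aldehyde.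

Step 3
Reactants: 4 methyl (E)-3-methoxyacrylate
Product: 5 sodium (E)-3-methoxyacrylate
Conditions: NaOH (1.0 equiv), H2O–MeOH, rt to 40 °C; evaporate, dry in vacuo
Reagents that add atoms: sodium hydroxide, [Na+].[OH-]
Why: Ester saponification leaves the base-stable enol ether and its E geometry untouched, and isolation as the dry sodium salt spares the acid-labile enol ether any aqueous acid.

Step 4
Reactants: 5 sodium (E)-3-methoxyacrylate
Product: 6 (E)-3-methoxyacryloyl chloride
Conditions: (COCl)2, Et2O, 0 °C to rt; filter, distil under reduced pressure
Reagents that add atoms: oxalyl chloride, O=C(Cl)C(=O)Cl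
Why: Acyl chloride formation from a carboxylate salt and oxalyl chloride runs through a mixed anhydride that collapses with loss of CO and CO2, so no HCl is released that could add to the enol ether.

Step 5
Reactants: 7 chromium hexacarbonyl Cr(CO)6; 6 (E)-3-methoxyacryloyl chloride
Product: 10 pentacarbonyl[(E)-1,3-dimethoxyprop-2-en-1-ylidene]chromium, via disodium pentacarbonylchromate Na2Cr(CO)5 8 (not isolated), via acylate Na[(CO)5CrC(O)CH=CHOMe] 9 (not isolated)
Conditions: NaC10H8 (sodium naphthalenide), THF, −78 °C; 6, −78 to 0 °C; evaporate; Me3OBF4, CH2Cl2, 0 °C to rt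
Reagents that add atoms: trimethyloxonium tetrafluoroborate, C[O+](C)C.F[B-](F)(F)F
Why: In the Semmelhack–Hegedus route to Fischer carbene complexes, two-electron reduction of Cr(CO)6 gives a strongly nucleophilic dianion that is acylated at the metal by the acid chloride, and hard O-methylation of the acylate with the Meerwein salt should give the methoxycarbene without recourse to an elimination-prone 2-methoxyvinyllithium.

Step 6
Reactants: 10 pentacarbonyl[(E)-1,3-dimethoxyprop-2-en-1-ylidene]chromium; 3 tricos-1-yne
Product: 12 6-n-heneicosyl-2,4-dimethoxyphenol, via tricarbonyl(η6-6-heneicosyl-2,4-dimethoxyphenol)chromium 11 (not isolated)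
Conditions: THF (degassed), 55 °C, Ar; then air, Et2O, daylight, rt; filter through silica
Reagents that add atoms: none
Why: Heating expels one carbonyl ligand from 10, alkyne 3 binds and inserts into the Cr=C bond with its CH terminus joining the carbene carbon (C4–C5), and a carbonyl ligand then migrates onto the chain-bearing carbon (C6–C1) to give a chromium-bound dienylketene. The one ring formed, the benzene ring, closes by 6π electrocyclisation between the ketene carbon and the methoxy-bearing vinyl carbon (C1–C2), after which enolisation of the cyclohexadienone gives the phenol as its Cr(CO)3 complex 11, and air with light oxidises the zerovalent metal away to free 12. The closest known reaction type is the Dötz benzannulation of alkenyl(methoxy)carbene chromium complexes with terminal alkynes, which delivers 4-methoxyphenols. No stereocentre is created, and the E geometry of 10 disappears on aromatisation. The step needs regioselective insertion, secured by the steric contrast between the C21 chain and hydrogen, which puts the chain carbon next to the carbonyl-derived C1 so that OH, the two OMe groups and the chain fall at C1, C2, C4 and C6. It also needs carbonyl insertion to outrun five-membered ring closure, which is favoured by chromium as the metal, by oxygen rather than nitrogen donors at the carbene carbon and the vinyl terminus, by an alkenyl rather than an aryl carbene, and by THF at moderate temperature.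

Compound list
1 | 1-docosanol | CCCCCCCCCCCCCCCCCCCCCCO | starting material
2 | docosanal | CCCCCCCCCCCCCCCCCCCCCC=O | intermediate
3 | tricos-1-yne | C#CCCCCCCCCCCCCCCCCCCCCC | intermediate
4 | methyl (E)-3-methoxyacrylate | CO/C=C/C(=O)OC | starting material
5 | sodium (E)-3-methoxyacrylate | CO/C=C/C(=O)[O-].[Na+] | intermediate
6 | (E)-3-methoxyacryloyl chloride | CO/C=C/C(=O)Cl | intermediate
7 | chromium hexacarbonyl Cr(CO)6 | O=C=[Cr](=C=O)(=C=O)(=C=O)(=C=O)=C=O | starting material
8 | disodium pentacarbonylchromate Na2Cr(CO)5 | [Na+].[Na+].O=C=[Cr-2](=C=O)(=C=O)(=C=O)=C=O | intermediate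
9 | sodium pentacarbonyl[(E)-3-methoxyacryloyl]chromate Na[(CO)5CrC(O)CH=CHOMe] | [Na+].CO/C=C/C([O-])=[Cr](=C=O)(=C=O)(=C=O)(=C=O)=C=O | intermediate
10 | pentacarbonyl[(E)-1,3-dimethoxyprop-2-en-1-ylidene]chromium | CO/C=C/C(OC)=[Cr](=C=O)(=C=O)(=C=O)(=C=O)=C=O | intermediate
11 | tricarbonyl(η6-6-heneicosyl-2,4-dimethoxyphenol)chromium | CCCCCCCCCCCCCCCCCCCCCc1cc(OC)cc(OC)c1O.O=C=[Cr](=C=O)=C=O | intermediate
12 | 6-n-heneicosyl-2,4-dimethoxyphenol | CCCCCCCCCCCCCCCCCCCCCc1cc(OC)cc(OC)c1O | target

Total step count: 6
Longest linear sequence: 4 steps (4 → 5 → 6 → 10 → 12). The alkyne branch (1 → 2 → 3) joins in step 6.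

Steps most likely to fail

1. Step 6. The β-oxygen donor makes the vinylcarbene intermediate electron-rich, so carbonyl migration may lag behind direct five-membered ring closure. Oligomerisation of the terminal alkyne and over-oxidation of the electron-rich phenol during demetalation may erode the outcome further. The fallback sets out from 7 and 3 and returns at 12. It leaves the donor out of the annulation and brings in the C2 oxygen afterwards.
 - (E)-Me3SiCH=CHLi, from (E)-(2-bromovinyl)trimethylsilane and t-BuLi, would add to 7 to give the lithium acylate Li[(CO)5CrC(O)CH=CHSiMe3] F1.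
 - Me3OBF4 would convert F1 into pentacarbonyl[(E)-1-methoxy-3-(trimethylsilyl)prop-2-en-1-ylidene]chromium F2, a stable equivalent of the parent vinylcarbene complex.
 - Heating F2 with 3 in THF should give, after a carbon-to-oxygen silyl shift in the cyclohexadienone, tricarbonyl[η6-(2-heneicosyl-4-methoxyphenoxy)trimethylsilane]chromium F3.
 - Air and dilute aqueous acid would then release 2-heneicosyl-4-methoxyphenol F4.
 - Bromination with NBS and catalytic i-Pr2NH in CH2Cl2, at the only free position ortho to the hydroxyl, would give 2-bromo-6-heneicosyl-4-methoxyphenol F5.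
 - Ullmann-type methoxylation (NaOMe, CuBr, DMF–MeOH, 110 °C) would lead to 12.

2. Step 5. Electron transfer from the dianion to the acid chloride, or attack at the β-carbon with loss of methoxide, may compete with acylation at the carbonyl group, and the acid chloride may polymerise before it is consumed. The fallback sets out from 7 and returns at 10. It builds the carbene by the Fischer route and installs the vinyl oxygen by conjugate addition.
 - LiC≡CSiMe3, from ethynyltrimethylsilane and n-BuLi, would add to 7 to give the lithium acylate Li[(CO)5CrC(O)C≡CSiMe3] F6.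
 - Me3OBF4 would give pentacarbonyl[1-methoxy-3-(trimethylsilyl)prop-2-yn-1-ylidene]chromium F7.
 - Methanol with catalytic NaOMe at low temperature should remove the silyl group and add across the activated triple bond to give 10.
 - Alkoxide exchange at the carbene carbon is degenerate here, because both groups are methoxy.

3. Step 2. The waxy aldehyde may separate from the methanolic medium, and base-induced aldol self-condensation may then overtake the olefination. The fallback sets out from 2 and returns at 3. It uses the two-stage Corey–Fuchs sequence in aprotic solvents.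
 - CBr4 and PPh3 in CH2Cl2 would give 1,1-dibromotricos-1-ene F8.
 - n-BuLi (2 equiv) in THF at −78 °C would convert F8 by bromine–lithium exchange and rearrangement into tricos-1-ynyllithium F9.
 - Quenching F9 with water would give 3.

Further compounds
F1 | step 6 | lithium pentacarbonyl[(E)-3-(trimethylsilyl)acryloyl]chromate Li[(CO)5CrC(O)CH=CHSiMe3] | [Li+].[O-]C(/C=C/[Si](C)(C)C)=[Cr](=C=O)(=C=O)(=C=O)(=C=O)=C=O
F2 | step 6 | pentacarbonyl[(E)-1-methoxy-3-(trimethylsilyl)prop-2-en-1-ylidene]chromium | COC(/C=C/[Si](C)(C)C)=[Cr](=C=O)(=C=O)(=C=O)(=C=O)=C=O
F3 | step 6 | tricarbonyl[η6-(2-heneicosyl-4-methoxyphenoxy)trimethylsilane]chromium | CCCCCCCCCCCCCCCCCCCCCc1cc(OC)ccc1O[Si](C)(C)C.O=C=[Cr](=C=O)=C=O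
F4 | step 6 | 2-heneicosyl-4-methoxyphenol | CCCCCCCCCCCCCCCCCCCCCc1cc(OC)ccc1O
F5 | step 6 | 2-bromo-6-heneicosyl-4-methoxyphenol | CCCCCCCCCCCCCCCCCCCCCc1cc(OC)cc(Br)c1O
F6 | step 5 | lithium pentacarbonyl[3-(trimethylsilyl)propynoyl]chromate Li[(CO)5CrC(O)C≡CSiMe3] | [Li+].[O-]C(C#C[Si](C)(C)C)=[Cr](=C=O)(=C=O)(=C=O)(=C=O)=C=O
F7 | step 5 | pentacarbonyl[1-methoxy-3-(trimethylsilyl)prop-2-yn-1-ylidene]chromium | COC(C#C[Si](C)(C)C)=[Cr](=C=O)(=C=O)(=C=O)(=C=O)=C=O
F8 | step 2 | 1,1-dibromotricos-1-ene | CCCCCCCCCCCCCCCCCCCCCC=C(Br)Br
F9 | step 2 | tricos-1-ynyllithium | [Li]C#CCCCCCCCCCCCCCCCCCCCCCC
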